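Ring B (C1, C6, C7, C8, C9, C10) carries the aminated quaternary C10 next to ring-fusion C1 and para to C7, the carbon holding the chlorinated oxane: the substitution pattern of a Diels–Alder adduct. A catalytic asymmetric [4+2] cycloaddition of methacrolein to a 2-(oxanyl)-1,3-diene therefore forges C8–C9 and C1–C10 at once and sets C1 and C10; the formyl group later becomes the formamide nitrogen by Curtius rearrangement. The diene is assembled from (S)-linalool, whose ten carbons become the oxane, C7 and C6, and from a (Z)-iodoalkenyl aldehyde; the C6=C7 alkene left by the cycloaddition is used to close ring A by a Heck reaction followed by carboxyl-directed hydrogenation.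

Key step: step 7

Remarks on the chemistry:
- Locants used in the text (carbons of intermediates are named by their place in the target): ring A = C1 to C6 with C4(Me)=C5; ring B = C1, C6, C7, C8, C9, C10; C10 bears methyl and nitrogen; C7 bears oxane carbon C11; oxane = O, C11 (methyl), C12, C13, C14 (chlorine), C15 (two methyls).
- (S)-(+)-Linalool is taken to be available in high enantiomeric purity.
- The (R)-configured catalyst of step 7 is assumed to expose the enal face that leads to 17; should the sense prove opposite, its enantiomer is used and nothing else changes.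

Step 1
Reactants: 1 (S)-(+)-linalool
Product: 2 (3R,6S)-3-chloro-6-ethenyl-2,2,6-trimethyloxane
Conditions: Et2SCl·SbCl6 (chlorodiethylsulfonium hexachloroantimonate), MeNO2, −25 °C, then aq. NaHCO3; chromatographic separation from the C3 epimer
Reagents that add atoms: chlorodiethylsulfonium hexachloroantimonate (CC[S+](Cl)CC.Cl[Sb-](Cl)(Cl)(Cl)(Cl)Cl)
Why: Chloronium-induced 6-endo haloetherification in which the tertiary hydroxyl opens the chloronium ion of the trisubstituted alkene at its tertiary carbon with anti addition through a chair, C11 coming unchanged from linalool while C14 is set with little bias because vinyl and methyl are of similar size, so both C14 epimers are expected and the isomer with chlorine trans to vinyl is the one carried on.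

Step 2
Reactants: 2 (3R,6S)-3-chloro-6-ethenyl-2,2,6-trimethyloxane
Product: 3 1-[(2S,5R)-5-chloro-2,6,6-trimethyloxan-2-yl]ethan-1-one
Conditions: PdCl2(Quinox) [Quinox = 2-(4,5-dihydrooxazol-2-yl)quinoline] (5 mol %), AgSbF6, aq. t-BuOOH, CH2Cl2, 0 °C to rt
Reagents that add atoms: tert-butyl hydroperoxide (CC(C)(C)OO)
Why: Catalyst-controlled Tsuji–Wacker oxidation should give the methyl ketone even next to the allylic ether oxygen and touches neither stereocentre nor the secondary chloride.

Step 3
Reactants: 4 2-(2-bromoethyl)-1,3-dioxolane; 5 propyne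
Product: 9 2-[(3Z)-4-iodo-3-methylbut-3-en-1-yl]-1,3-dioxolane, via Grignard reagent 6 (not isolated), via alkylcopper 7 (not isolated), via (Z)-alkenylcopper 8 (not isolated)
Conditions: Mg, THF; CuBr·SMe2, Et2O/Me2S, −45 °C; 5, −25 °C; I2, −40 to 0 °C
Reagents that add atoms: iodine (II)
Why: Normant carbocupration adds the alkylcopper syn across propyne with copper on the terminal carbon, and iodinolysis with retention gives the (Z)-iodoalkene in which iodine is cis to the chain.

Step 4
Reactants: 9 2-[(3Z)-4-iodo-3-methylbut-3-en-1-yl]-1,3-dioxolane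
Product: 10 (4Z)-5-iodo-4-methylpent-4-enal
Conditions: 1 M HCl, THF, rt
Reagents that add atoms: water (O)
Why: Acid-catalysed acetal hydrolysis frees the aldehyde without touching the vinyl iodide.

Step 5
Reactants: 3 1-[(2S,5R)-5-chloro-2,6,6-trimethyloxan-2-yl]ethan-1-one; 10 (4Z)-5-iodo-4-methylpent-4-enal
Product: 14 (2E,6Z)-1-[(2S,5R)-5-chloro-2,6,6-trimethyloxan-2-yl]-7-iodo-6-methylhepta-2,6-dien-1-one, via lithium enolate 11 (not isolated), via lithium aldolate 12 (not isolated), via aldol mesylate 13 (not isolated)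
Conditions: LiN(i-Pr)2, THF, −78 °C; 10; MsCl, Et3N, −78 to 0 °C; DBU, rt
Reagents that add atoms: none
Why: Directed aldol condensation in which the ketone can enolise only at its methyl group (the other α-carbon is quaternary), addition to the aldehyde and E1cB loss of mesylate giving the (E)-enone with no stereocentre touched.

Step 6
Reactants: 14 (2E,6Z)-1-[(2S,5R)-5-chloro-2,6,6-trimethyloxan-2-yl]-7-iodo-6-methylhepta-2,6-dien-1-one
Product: 15 (3R,6S)-3-chloro-6-[(3E,7Z)-8-iodo-7-methylocta-1,3,7-trien-2-yl]-2,2,6-trimethyloxane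
Conditions: Ph3PCH3Br, NaN(SiMe3)2, THF, 0 °C to rt
Reagents that add atoms: methyltriphenylphosphonium bromide (C[P+](c1ccccc1)(c1ccccc1)c1ccccc1.[Br-])
Why: Wittig methylenation of the ketone supplies C8 and gives the 2-substituted 1,3-diene with the (E)-alkene and the (Z)-vinyl iodide intact.

Step 7
Reactants: 15 (3R,6S)-3-chloro-6-[(3E,7Z)-8-iodo-7-methylocta-1,3,7-trien-2-yl]-2,2,6-trimethyloxane; 16 methacrolein (2-methylprop-2-enal)
Product: 17 (1R,2S)-4-[(2S,5R)-5-chloro-2,6,6-trimethyloxan-2-yl]-2-[(3Z)-4-iodo-3-methylbut-3-en-1-yl]-1-methylcyclohex-3-ene-1-carbaldehyde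
Conditions: 16 (3 equiv), (R)-3,3-diphenyl-1-(o-tolyl)tetrahydropyrrolo[1,2-c][1,3,2]oxazaborole and Tf2NH (20 mol % each), CH2Cl2, −78 to −40 °C
Reagents that add atoms: none
Why: Concerted, asynchronous normal-demand [4+2] cycloaddition of the boron-bound s-trans enal to the s-cis diene, the closest known reaction type being the oxazaborolidinium-catalysed Diels–Alder reaction of 2-substituted acroleins with alkyl-substituted dienes (the addition of acroleins to 2-methylpenta-1,3-diene is the classical regiochemical model). Ring B is closed by intermolecular suprafacial–suprafacial cycloaddition that forms C8–C9 and C1–C10 in the same step and leaves the C6=C7 alkene. Regioselectivity follows from the diene HOMO, whose largest coefficient lies on the unsubstituted terminus C8 (reinforced by the alkyl group on C1 and the tertiary alkyl group on C7), so C8 joins the β-carbon of the enal and the formyl-bearing carbon becomes C10 next to C1. C1 and C10 are set relative to each other by the (E)-geometry of the diene and the endo position of the activated formyl group (formyl cis to the C1 side chain, methyl trans), and in the absolute sense by the catalyst, which shields one face of the enal, the oxane stereocentres being too remote to compete. The bulky substituent on C7 holds the diene s-cis, the vinyl iodide and the alkyl chloride are spectators, and the low temperature and catalytic amount of acid are chosen to spare the allylic tertiary ether.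

Step 8
Reactants: 17 (1R,2S)-4-[(2S,5R)-5-chloro-2,6,6-trimethyloxan-2-yl]-2-[(3Z)-4-iodo-3-methylbut-3-en-1-yl]-1-methylcyclohex-3-ene-1-carbaldehyde
Product: 18 (1R,4aR,8aS)-4-[(2S,5R)-5-chloro-2,6,6-trimethyloxan-2-yl]-1,6-dimethyl-1,2,4a,7,8,8a-hexahydronaphthalene-1-carbaldehyde
Conditions: Pd(OAc)2 (10 mol %), PPh3 (25 mol %), Ag2CO3, MeCN, 75 °C
Reagents that add atoms: none
Why: Intramolecular Heck reaction in which zerovalent palladium inserts into the (Z)-vinyl iodide, 6-exo syn carbopalladation of C6=C7 occurs from the face that carries the tether (C5 joins C6 cis to the C1 side chain, giving the cis ring fusion) and syn β-hydride elimination towards C8 gives the 4,7-diene, silver carbonate suppressing alkene migration.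

Step 9
Reactants: 18 (1R,4aR,8aS)-4-[(2S,5R)-5-chloro-2,6,6-trimethyloxan-2-yl]-1,6-dimethyl-1,2,4a,7,8,8a-hexahydronaphthalene-1-carbaldehyde
Product: 19 (1R,4aR,8aS)-4-[(2S,5R)-5-chloro-2,6,6-trimethyloxan-2-yl]-1,6-dimethyl-1,2,4a,7,8,8a-hexahydronaphthalene-1-carboxylic acid
Conditions: NaClO2, NaH2PO4, 2-methylbut-2-ene, t-BuOH/H2O, 0 °C to rt
Reagents that add atoms: sodium chlorite ([Na+].[O-]Cl=O)
Why: Pinnick oxidation converts the α-quaternary aldehyde into the acid under buffered conditions while the scavenger protects the two alkenes from hypochlorous acid.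

Step 10
Reactants: 19 (1R,4aR,8aS)-4-[(2S,5R)-5-chloro-2,6,6-trimethyloxan-2-yl]-1,6-dimethyl-1,2,4a,7,8,8a-hexahydronaphthalene-1-carboxylic acid
Product: 20 (1R,4R,4aR,8aS)-4-[(2S,5R)-5-chloro-2,6,6-trimethyloxan-2-yl]-1,6-dimethyl-1,2,3,4,4a,7,8,8a-octahydronaphthalene-1-carboxylic acid
Conditions: [Rh(C7H8)(Ph2P(CH2)4PPh2)]BF4 (10 mol %), H2 (60 bar), Et3N (1 equiv), CH2Cl2, rt
Reagents that add atoms: none
Why: Carboxylate-directed homogeneous hydrogenation in which the cationic rhodium catalyst is held by the C10 carboxyl group and delivers hydrogen to the C7=C8 alkene (the cyclohex-3-enecarboxylic acid motif) from the face of that group, setting C7 with its hydrogen cis to C5 and the oxane equatorial, while the remote C4=C5 alkene, which this catalyst reduces only slowly without direction, should remain.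

Step 11
Reactants: 20 (1R,4R,4aR,8aS)-4-[(2S,5R)-5-chloro-2,6,6-trimethyloxan-2-yl]-1,6-dimethyl-1,2,3,4,4a,7,8,8a-octahydronaphthalene-1-carboxylic acid
Product: 23 N-[(1R,4R,4aR,8aS)-4-[(2S,5R)-5-chloro-2,6,6-trimethyloxan-2-yl]-1,6-dimethyl-1,2,3,4,4a,7,8,8a-octahydronaphthalen-1-yl]formamide, via acyl azide 21 (not isolated), via isocyanate 22 (not isolated)
Conditions: (PhO)2P(O)N3, Et3N, toluene, rt to 90 °C; then HCO2H (3 equiv), 60 °C
Reagents that add atoms: diphenylphosphoryl azide (O=P(N=[N+]=[N-])(Oc1ccccc1)Oc1ccccc1); formic acid (OC=O)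
Why: Curtius rearrangement of the acyl azide gives the tertiary isocyanate with retention at C10, and addition of formic acid followed by loss of carbon dioxide from the mixed anhydride leaves the formamide.

Compound list
1 | (S)-(+)-linalool | C=C[C@](O)(C)CCC=C(C)C | starting material
2 | (3R,6S)-3-chloro-6-ethenyl-2,2,6-trimethyloxane | C=C[C@]1(C)CC[C@@H](Cl)C(C)(C)O1 | intermediate
3 | 1-[(2S,5R)-5-chloro-2,6,6-trimethyloxan-2-yl]ethan-1-one | CC(=O)[C@]1(C)CC[C@@H](Cl)C(C)(C)O1 | intermediate
4 | 2-(2-bromoethyl)-1,3-dioxolane | BrCCC1OCCO1 | starting material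
5 | propyne | CC#C | starting material
6 | [2-(1,3-dioxolan-2-yl)ethyl]magnesium bromide | Br[Mg]CCC1OCCO1 | intermediate
7 | [2-(1,3-dioxolan-2-yl)ethyl]copper | [Cu]CCC1OCCO1 | intermediate
8 | [(1Z)-4-(1,3-dioxolan-2-yl)-2-methylbut-1-en-1-yl]copper | [Cu]/C=C(/C)CCC1OCCO1 | intermediate
9 | 2-[(3Z)-4-iodo-3-methylbut-3-en-1-yl]-1,3-dioxolane | I/C=C(/C)CCC1OCCO1 | intermediate
10 | (4Z)-5-iodo-4-methylpent-4-enal | O=CCC/C(C)=C\I | intermediate
11 | lithium enolate of 3 (enolised at the methyl group) | [Li]OC(=C)[C@]1(C)CC[C@@H](Cl)C(C)(C)O1 | intermediate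
12 | lithium aldolate from 11 and 10 (carbinol centre as a mixture) | [Li]OC(CC(=O)[C@]1(C)CC[C@@H](Cl)C(C)(C)O1)CC/C(C)=C\I | intermediate
13 | methanesulfonate of the aldol (carbinol centre as a mixture) | CS(=O)(=O)OC(CC(=O)[C@]1(C)CC[C@@H](Cl)C(C)(C)O1)CC/C(C)=C\I | intermediate
14 | (2E,6Z)-1-[(2S,5R)-5-chloro-2,6,6-trimethyloxan-2-yl]-7-iodo-6-methylhepta-2,6-dien-1-one | O=C(/C=C/CC/C(C)=C\I)[C@]1(C)CC[C@@H](Cl)C(C)(C)O1 | intermediate
15 | (3R,6S)-3-chloro-6-[(3E,7Z)-8-iodo-7-methylocta-1,3,7-trien-2-yl]-2,2,6-trimethyloxane | C=C(/C=C/CC/C(C)=C\I)[C@]1(C)CC[C@@H](Cl)C(C)(C)O1 | intermediate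
16 | methacrolein (2-methylprop-2-enal) | CC(=C)C=O | starting material
17 | (1R,2S)-4-[(2S,5R)-5-chloro-2,6,6-trimethyloxan-2-yl]-2-[(3Z)-4-iodo-3-methylbut-3-en-1-yl]-1-methylcyclohex-3-ene-1-carbaldehyde | O=C[C@]1(C)CCC([C@]2(C)CC[C@@H](Cl)C(C)(C)O2)=C[C@@H]1CC/C(C)=C\I | intermediate
18 | (1R,4aR,8aS)-4-[(2S,5R)-5-chloro-2,6,6-trimethyloxan-2-yl]-1,6-dimethyl-1,2,4a,7,8,8a-hexahydronaphthalene-1-carbaldehyde (cis-fused) | CC1=C[C@H]2C([C@]3(C)CC[C@@H](Cl)C(C)(C)O3)=CC[C@@](C)(C=O)[C@H]2CC1 | intermediate
19 | (1R,4aR,8aS)-4-[(2S,5R)-5-chloro-2,6,6-trimethyloxan-2-yl]-1,6-dimethyl-1,2,4a,7,8,8a-hexahydronaphthalene-1-carboxylic acid | CC1=C[C@H]2C([C@]3(C)CC[C@@H](Cl)C(C)(C)O3)=CC[C@@](C)(C(=O)O)[C@H]2CC1 | intermediate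
20 | (1R,4R,4aR,8aS)-4-[(2S,5R)-5-chloro-2,6,6-trimethyloxan-2-yl]-1,6-dimethyl-1,2,3,4,4a,7,8,8a-octahydronaphthalene-1-carboxylic acid | CC1=C[C@H]2[C@H]([C@]3(C)CC[C@@H](Cl)C(C)(C)O3)CC[C@@](C)(C(=O)O)[C@H]2CC1 | intermediate
21 | acyl azide of 20 | CC1=C[C@H]2[C@H]([C@]3(C)CC[C@@H](Cl)C(C)(C)O3)CC[C@@](C)(C(=O)N=[N+]=[N-])[C@H]2CC1 | intermediate
22 | isocyanate from 21 (N=C=O on C10, configuration retained) | CC1=C[C@H]2[C@H]([C@]3(C)CC[C@@H](Cl)C(C)(C)O3)CC[C@@](C)(N=C=O)[C@H]2CC1 | intermediate
23 | N-[(1R,4R,4aR,8aS)-4-[(2S,5R)-5-chloro-2,6,6-trimethyloxan-2-yl]-1,6-dimethyl-1,2,3,4,4a,7,8,8a-octahydronaphthalen-1-yl]formamide | CC1=C[C@H]2[C@H]([C@]3(C)CC[C@@H](Cl)C(C)(C)O3)CC[C@@](C)(NC=O)[C@H]2CC1 | target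

Total step count: 11. Longest linear sequence: 9 steps (steps 1, 2, 5, 6, 7, 8, 9, 10, 11).

Steps most likely to fail, each with a fallback:

Step 7 (key cycloaddition). The acid catalyst may ionise the allylic tertiary ether or polymerise the diene, and the endo or facial preference may be low, giving C1/C10 diastereomers. The fallback sets out from 15 and avoids acid altogether: heating 15 with 2-nitropropene in toluene (60 °C, radical inhibitor) should give the nitro adduct F1 with nitro endo, the two face diastereomers being separated. The Heck conditions of step 8 then give the bicyclic nitro diene F2; Zn in AcOH reduces the tertiary nitro group to the amine F3; acetic formic anhydride gives the formamide F4; and hydrogenation directed by the formamide carbonyl with [Ir(C8H12)(PCy3)(C5H5N)]PF6 and H2 reduces C7=C8 from the face of the nitrogen substituent. This comes back to the route at 23.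

Step 10 (directed hydrogenation). The rhodium hydride may also reduce or migrate the C4=C5 alkene, or hydrogen may be delivered to the open face opposite the carboxyl group, giving the C7 epimer. The fallback sets out from 18 and uses hydroxyl–iridium delivery instead: NaBH4 in MeOH gives the primary alcohol F5; [Ir(C8H12)(PCy3)(C5H5N)]PF6 and H2 in CH2Cl2 reduce the homoallylic-type alkene C7=C8 from the face of the hydroxymethyl group to give F6; oxidation with TEMPO and PhI(OAc)2 followed by NaClO2 returns the acid. This comes back to the route at 20.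

Step 1 (chlorocyclisation). Chloronium formation has no facial bias next to a centre carrying vinyl and methyl, and 5-exo closure or ene-type allylic chlorination may compete, so the wanted isomer may be a minor part of the mixture. The fallback sets out from 1 and makes the cyclisation substrate-controlled: the Wacker conditions of step 2 applied to 1 give the hydroxy ketone F7; 1,2-bis(trimethylsilyloxy)ethane with catalytic TMSOTf (CH2Cl2, −78 °C) gives the dioxolane F8, whose bulky ketal must sit equatorial in the chair-like chloroetherification; the conditions of step 1 should then place chlorine trans to it and give the chloro-oxane ketal F9; aqueous acid removes the ketal. This comes back to the route at 3.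

Further compounds
F1 | step 7 | analogue of 17 with a nitro group in place of the formyl group (nitro cis to the side chain) | [O-][N+](=O)[C@]1(C)CCC([C@]2(C)CC[C@@H](Cl)C(C)(C)O2)=C[C@@H]1CC/C(C)=C\I
F2 | step 7 | analogue of 18 with a nitro group in place of the formyl group | CC1=C[C@H]2C([C@]3(C)CC[C@@H](Cl)C(C)(C)O3)=CC[C@@](C)([N+](=O)[O-])[C@H]2CC1
F3 | step 7 | analogue of 18 with a primary amino group in place of the formyl group | CC1=C[C@H]2C([C@]3(C)CC[C@@H](Cl)C(C)(C)O3)=CC[C@@](C)(N)[C@H]2CC1
F4 | step 7 | 7,8-didehydro analogue of 23 (formamide on C10, alkenes C4=C5 and C7=C8) | CC1=C[C@H]2C([C@]3(C)CC[C@@H](Cl)C(C)(C)O3)=CC[C@@](C)(NC=O)[C@H]2CC1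
F5 | step 10 | primary alcohol from 18 (hydroxymethyl in place of formyl) | CC1=C[C@H]2C([C@]3(C)CC[C@@H](Cl)C(C)(C)O3)=CC[C@@](C)(CO)[C@H]2CC1
F6 | step 10 | primary alcohol corresponding to 20 (hydroxymethyl in place of carboxyl) | CC1=C[C@H]2[C@H]([C@]3(C)CC[C@@H](Cl)C(C)(C)O3)CC[C@@](C)(CO)[C@H]2CC1
F7 | step 1 | (3S)-3-hydroxy-3,7-dimethyloct-6-en-2-one | CC(=O)[C@](O)(C)CCC=C(C)C
F8 | step 1 | (2S)-6-methyl-2-(2-methyl-1,3-dioxolan-2-yl)hept-5-en-2-ol | CC1(OCCO1)[C@](O)(C)CCC=C(C)C
F9 | step 1 | 2-[(2S,5R)-5-chloro-2,6,6-trimethyloxan-2-yl]-2-methyl-1,3-dioxolane | CC1(OCCO1)[C@]2(C)CC[C@@H](Cl)C(C)(C)O2
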